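## Analysis of the target

The target is a 5,7-dihydroxyflavanone. Ring A is fused to the dihydropyranone ring C, whose only stereocentre, C2 (S), carries ring B. Ring B is a 3',5'-dimethoxyphenyl ring whose O4' is alkylated by an arylglycerol chain: C8'' (S) bears O4', the hydroxymethyl carbon C9'' and the carbinol carbon C7'' (R), and C7'' is bonded to the ipso carbon of the 4-hydroxy-3-methoxyphenyl ring G. C7'' and C8'' are neighbours in the erythro (anti) relationship, whereas C2 lies across ring B, six bonds from C8'', so the pair and the single centre must be set independently. The molecule is fragile in three ways: ring C opens by retro-oxa-Michael reaction to the 2'-hydroxychalcone under base, which racemises C2; the C7'' alcohol is benzylic and para to a phenol, so it can ionise under acid and can be hydrogenolysed; and the three free phenols are oxidation-prone. The hard part is the O4'–C8'' ether, an oxygen flanked by two methoxy groups on a secondary stereogenic carbon, combined with the need for the erythro isomer in one absolute sense. The strategy rests on two facts. C8'' carries O4' and two carbons at the alcohol oxidation level (C7'' and C9''), so without ring G it is the central carbon of a prochiral 2-aryloxypropane-1,3-diol. C7'' is a secondary carbinol attached directly to ring G, so it is the adduct of an aldehyde and an aryl–metal reagent and can be set from C8'' by 1,2-induction.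

## Retrosynthetic reasoning

**25 ⇒ 24.** The three O–benzyl bonds of tris-benzyl ether 24 are cut last. Benzyl survives the organolithium, titanium, boron and rhodium steps and is removed in one neutral hydrogenolysis, so the free target never meets acid or base.

**24 ⇒ 23.** The 7'',9''-diol of 24 is traced to the isopropylidene acetal 23. The acetal is hydrolysed while the phenols are still benzylated, so acid never meets the free para-phenol next to the benzylic alcohol.

**23 ⇒ 18 + 22.** The C2–C1' bond is cut, giving boronic acid 18 (ring B with the whole side chain) and chromone 22 (rings A and C). This is the one bond that splits the molecule into two pieces of similar size and lets C2 be created last under catalyst control, independent of the remote C7''/C8'' pair. A base-mediated closure of ring C would give no control at C2. The forward reaction must deliver the aryl group to the Re face of C2 of 22 and protonate the enolate without opening ring C.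

**22 ⇒ 20 ⇒ 19.** Chromone 22 gives up C2 (cutting O1–C2 and C2–C3) to return acetophenone 20, the 4,6-di-O-benzyl ether of 19. The hydrogen-bonded ortho hydroxyl of 19 is left free and becomes O1.

**18 ⇒ 15 ⇒ 14 ⇒ 13.** The C–B bond of 18 goes back to the C–Br bond of 15; the bromine para to O4' is carried from phenol 4 as a latent metal. Acetonide 15 comes from diol 14 and this from silyl ether 13. The acetal removes both acidic hydrogens before halogen–metal exchange and locks C7''/C8'' in a ring where their relative configuration can be read.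

**13 ⇒ 10 + 12 (key disconnection).** The bond from C7'' to the ipso carbon of ring G is cut, giving aldehyde 10 and aryltitanium 12. Cutting here leaves C8'' as the only stereocentre of the electrophile, next to the reacting carbonyl, where its aryloxy group can decide the face. Cutting C7''–C8'' would need both centres set at once, and cutting O4'–C8'' would need substitution by a hindered oxygen at a secondary carbon. The forward addition must proceed without chelation and without enolising 10.

**12 ⇒ 11 ⇒ 2 ⇒ 1.** The titanium reagent comes from aryllithium 11, this from bromide 2, and 2 from phenol 1 by benzylation.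

**10 ⇒ 9 ⇒ 8 ⇒ 7 ⇒ 6.** Aldehyde 10 is the oxidation product of alcohol 9, which comes from acetate 8 and monoacetate 7. The two arms on C8'' differ only in protection and oxidation level; removing that difference reveals the prochiral diol 6. The forward step is an enzymatic differentiation of two enantiotopic hydroxymethyl groups.

**6 ⇒ 5 ⇒ 3 + 4.** The two alcohol carbons of 6 are the ester carbons of malonate 5. The O4'–C8'' bond is cut to phenol 4 and bromomalonate 3, so the crowded ether is made where C8'' is not yet stereogenic and is doubly activated toward substitution.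

## Alternatives that were turned down

**Alternative 1:** The disconnection is the C2–C1' bond, taken as the organising idea. Boronic acid 18 and chromone 22 would be joined by an enantioselective rhodium-catalysed conjugate addition to give the fully protected flavanone A1, which is the same compound as 23.
- For it: it is convergent, it creates C2 last under catalyst control, and it avoids a base-mediated closure of ring C.
- Against it: as the centre of the plan it says nothing about the erythro C7''/C8'' pair and the crowded O4'–C8'' ether, which must already be present in 18. It also places the main uncertainty at the point where the most advanced material is committed, because a 5-alkoxychromone is an electron-rich, hindered acceptor and the product can reopen.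
- Comparison: on C2 this alternative is as strong as the chosen plan, which uses the same bond construction as step 14. The chosen strategy adds a solution for C7''/C8'' that is tested early on material from inexpensive achiral precursors.

**Alternative 2:** The disconnection is the O4'–C8'' bond, formed with inversion at C8''. The phenoxide of 4 would open the trans cyclic sulfate A2, ethyl (4S,5R)-5-[3-methoxy-4-(pivaloyloxy)phenyl]-1,3,2-dioxathiolane-4-carboxylate 2,2-dioxide, at the carbon α to the ester. The two centres of A2 would come from a catalytic asymmetric dihydroxylation. Acid hydrolysis of the sulfate monoester would give the erythro hydroxy ester A3, ethyl (2R,3R)-2-(4-bromo-2,6-dimethoxyphenoxy)-3-hydroxy-3-[3-methoxy-4-(pivaloyloxy)phenyl]propanoate.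
- For it: both centres derive from a very predictable catalytic reaction, the inversion converts the syn diol geometry into the erythro ether, and the ester directs the nucleophile to C8''. On predictability of absolute configuration it is stronger than a lipase step whose sense must be verified.
- Against it: the nucleophile is a phenoxide flanked by two methoxy groups and must attack a secondary carbon. The α-hydrogen of A2 is acidic, so elimination across C7''–C8'' and epimerisation of A3 compete. The benzylic C7''–O bond is a second electrophilic site, and the pivalate can be transferred to the phenoxide. Afterwards the ester must be reduced beside an aryl ester and the phenol protecting group exchanged, so the step count is no lower.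
- Comparison: the chosen route forms the same crowded ether on bromomalonate 3, at a carbon that is not stereogenic and has no regiochemical alternative, and introduces chirality afterwards by a reaction that does not involve the hindered oxygen.

**Alternative 3:** The disconnection is the C7''–C8'' bond. Aldehyde A4, 4-(benzyloxy)-3-methoxybenzaldehyde, would react with the (E)-γ-aryloxyallylboronate A5, 2-[(2E)-3-(4-bromo-2,6-dimethoxyphenoxy)prop-2-en-1-yl]-4,4,5,5-tetramethyl-1,3,2-dioxaborolane, under a chiral BINOL-derived phosphoric acid. A closed chair transition state would give the anti homoallylic alcohol A6, (1R,2S)-1-[4-(benzyloxy)-3-methoxyphenyl]-2-(4-bromo-2,6-dimethoxyphenoxy)but-3-en-1-ol.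
- For it: one catalytic step forms the C–C bond and both stereocentres, and the anti relationship follows from the (E) geometry. In stereocentres created per step it is stronger than the chosen plan.
- Against it: A5 carries the crowded aryloxy group and must be geometrically pure, since any (Z) isomer leads to the threo series. A4 is an electron-rich, sluggish aldehyde. The vinyl group of A6 stands in for the C9'' hydroxymethyl group, so oxidative cleavage and reduction are still needed. Those two steps expose two electron-rich rings to a strong oxidant and make C8'' epimerisable while C9'' is at the aldehyde level.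
- Comparison: the chosen strategy has C9'' at the correct oxidation level from the malonate stage, uses reagents of established behaviour, and relies on a stereocentre whose purity can be checked before use. It gives up the one-step creation of both centres for that.

Key step: step 8

**Remarks on the chemistry**

- The lipase is assumed to acetylate the pro-S hydroxymethyl group of 6, the sense expected by analogy with 2-alkoxypropane-1,3-diols; should the other arm react, the fallback for step 4 applies.
- The antipode of the diene ligand in step 14 is assumed to be the one that sends the aryl group to the Re face of C2; if the first antipode tried gives the 2R series, its mirror image is used.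

## Route

Step 1
Reactants: 1 4-bromo-2-methoxyphenol
Product: 2 1-(benzyloxy)-4-bromo-2-methoxybenzene
Conditions: BnBr, K2CO3, DMF, rt
Reagents that add atoms: benzyl bromide, BrCc1ccccc1
Why: Williamson etherification of a phenoxide with a benzylic bromide; the benzyl ether protects the ring G phenol against n-BuLi and is removed at the end by hydrogenolysis.

Step 2
Reactants: 3 diethyl bromomalonate; 4 4-bromo-2,6-dimethoxyphenol
Product: 5 diethyl 2-(4-bromo-2,6-dimethoxyphenoxy)propanedioate
Conditions: K2CO3, DMF, rt → 50 °C
Reagents that add atoms: none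
Why: SN2 displacement of bromide by the phenoxide; the carbon is activated by two ester groups, so even the phenoxide flanked by two methoxy groups should react, and no stereocentre is at stake.

Step 3
Reactants: 5 diethyl 2-(4-bromo-2,6-dimethoxyphenoxy)propanedioate
Product: 6 2-(4-bromo-2,6-dimethoxyphenoxy)propane-1,3-diol
Conditions: LiBH4, THF, MeOH (2 equiv), 0 °C → rt; aq. NH4Cl
Reagents that add atoms: none
Why: Hydride reduction of both esters to primary alcohols; LiBH4 is chosen because it leaves the aryl bromide untouched and is only weakly basic toward the acidic malonate C–H.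

Step 4
Reactants: 6 2-(4-bromo-2,6-dimethoxyphenoxy)propane-1,3-diol
Product: 7 (2S)-2-(4-bromo-2,6-dimethoxyphenoxy)-3-hydroxypropyl acetate
Conditions: Amano lipase PS (Burkholderia cepacia, immobilised), vinyl acetate, t-BuOMe, 25 °C
Reagents that add atoms: vinyl acetate, CC(=O)OC=C
Why: Lipase-catalysed irreversible transesterification with an enol ester; the enzyme distinguishes the two enantiotopic hydroxymethyl groups, and acetylation of the pro-S arm creates the C8'' stereocentre. Monoacetate of the wrong hand is the faster substrate for the second acetylation, so allowing a little diacetate to form should raise the enantiomeric purity of 7.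

Step 5
Reactants: 7 (2S)-2-(4-bromo-2,6-dimethoxyphenoxy)-3-hydroxypropyl acetate
Product: 8 (2R)-2-(4-bromo-2,6-dimethoxyphenoxy)-3-[(tert-butyldimethylsilyl)oxy]propyl acetate
Conditions: TBSCl, imidazole, CH2Cl2, 0 °C
Reagents that add atoms: tert-butyldimethylsilyl chloride, CC(C)(C)[Si](C)(C)Cl
Why: Silylation of the remaining primary alcohol, done at once on crude 7 because 1,3-acyl migration between the arms would racemise C8''. The descriptor changes from S to R only because CH2OSi outranks CH2OAc; no bond to C8'' is touched.

Step 6
Reactants: 8 (2R)-2-(4-bromo-2,6-dimethoxyphenoxy)-3-[(tert-butyldimethylsilyl)oxy]propyl acetate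
Product: 9 (2R)-2-(4-bromo-2,6-dimethoxyphenoxy)-3-[(tert-butyldimethylsilyl)oxy]propan-1-ol
Conditions: K2CO3 (0.2 equiv), MeOH, 0 °C
Reagents that add atoms: none
Why: Base-catalysed methanolysis of the primary acetate; the silyl ether and aryl bromide are inert, and with catalytic carbonate at 0 °C 1,3-silyl migration, which would interconvert the enantiomers of 9, should not compete.

Step 7
Reactants: 9 (2R)-2-(4-bromo-2,6-dimethoxyphenoxy)-3-[(tert-butyldimethylsilyl)oxy]propan-1-ol
Product: 10 (2S)-2-(4-bromo-2,6-dimethoxyphenoxy)-3-[(tert-butyldimethylsilyl)oxy]propanal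
Conditions: Dess–Martin periodinane, NaHCO3, CH2Cl2, 0 °C; cold aq. Na2S2O3/NaHCO3 wash; crude 10 used at once
Reagents that add atoms: none
Why: Dess–Martin oxidation of a primary alcohol to the aldehyde under buffered, non-basic conditions, which should avoid enolisation at C8''. The descriptor becomes S only because CHO outranks CH2OSi.

Step 8
Reactants: 10 (2S)-2-(4-bromo-2,6-dimethoxyphenoxy)-3-[(tert-butyldimethylsilyl)oxy]propanal; 2 1-(benzyloxy)-4-bromo-2-methoxybenzene
Product: 13 (1R,2S)-1-[4-(benzyloxy)-3-methoxyphenyl]-2-(4-bromo-2,6-dimethoxyphenoxy)-3-[(tert-butyldimethylsilyl)oxy]propan-1-ol, via [4-(benzyloxy)-3-methoxyphenyl]lithium 11 (not isolated), via [4-(benzyloxy)-3-methoxyphenyl]titanium triisopropoxide 12 (not isolated)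
Conditions: 2, n-BuLi, THF, −78 °C; ClTi(OiPr)3, −78 → −40 °C; then 10 in THF, −78 → −20 °C; aq. NH4Cl
Reagents that add atoms: none
Why: This is the addition of an aryl–titanium nucleophile to an aldehyde, the closest known reaction type being the non-chelation (Felkin–Anh) addition of organotitanium triisopropoxides to α-alkoxy aldehydes. Bromine–lithium exchange of 2 gives 11, and ClTi(OiPr)3 converts it into the tetravalent titanium reagent 12, which is far less basic than 11, so C8'' of 10 is not deprotonated, and which no longer exchanges with the aryl bromide of 10. Three isopropoxide ligands leave titanium a weak Lewis acid, and neither the aryl ether oxygen O4' nor the silyl ether oxygen is a good donor, so a chelate is not expected. The aldehyde should therefore react in the polar Felkin–Anh arrangement: the C8''–O4' bond antiperiplanar to the forming C–C bond, CH2OSi next to the carbonyl oxygen, and the aryl group approaching on the Bürgi–Dunitz trajectory past the C8'' hydrogen, onto the Re face of the carbonyl carbon. This sets C7'' as R, anti (erythro) to the unchanged 8''S centre; it is the only new stereocentre and no ring is closed. The selectivity needed is diastereofacial, and it is secured by the electronegative aryloxy group on C8'' together with the non-chelating reagent and protecting group. The configuration at C8'' is protected by using 10 cold and immediately.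

Step 9
Reactants: 13 (1R,2S)-1-[4-(benzyloxy)-3-methoxyphenyl]-2-(4-bromo-2,6-dimethoxyphenoxy)-3-[(tert-butyldimethylsilyl)oxy]propan-1-ol
Product: 14 (1R,2S)-1-[4-(benzyloxy)-3-methoxyphenyl]-2-(4-bromo-2,6-dimethoxyphenoxy)propane-1,3-diol
Conditions: Bu4NF, THF, 0 °C → rt
Reagents that add atoms: none
Why: Fluoride-induced cleavage of the primary silyl ether; the aryl bromide, benzyl ether and secondary benzylic alcohol are inert to Bu4NF.

Step 10
Reactants: 14 (1R,2S)-1-[4-(benzyloxy)-3-methoxyphenyl]-2-(4-bromo-2,6-dimethoxyphenoxy)propane-1,3-diol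
Product: 15 (4R,5S)-4-[4-(benzyloxy)-3-methoxyphenyl]-5-(4-bromo-2,6-dimethoxyphenoxy)-2,2-dimethyl-1,3-dioxane
Conditions: Me2C(OMe)2, PPTS (cat.), CH2Cl2, rt
Reagents that add atoms: 2,2-dimethoxypropane, COC(C)(C)OC
Why: Acid-catalysed transacetalisation of the 1,3-diol to the six-membered isopropylidene acetal, with PPTS mild enough not to ionise C7''. The erythro diol gives the 4,5-trans dioxane with both substituents equatorial, which would be expected to show a large H7''–H8'' coupling, while any threo contaminant would give the separable cis isomer.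

Step 11
Reactants: 15 (4R,5S)-4-[4-(benzyloxy)-3-methoxyphenyl]-5-(4-bromo-2,6-dimethoxyphenoxy)-2,2-dimethyl-1,3-dioxane
Product: 18 [4-({(4R,5S)-4-[4-(benzyloxy)-3-methoxyphenyl]-2,2-dimethyl-1,3-dioxan-5-yl}oxy)-3,5-dimethoxyphenyl]boronic acid, via aryllithium 16 (not isolated), via lithium aryltriisopropoxyborate 17 (not isolated)
Conditions: n-BuLi, THF, −78 °C; B(OiPr)3, −78 °C → rt; aq. NH4Cl
Reagents that add atoms: triisopropyl borate, CC(C)OB(OC(C)C)OC(C)C; water, O
Why: Bromine–lithium exchange, trapping of the aryllithium by a trialkyl borate and hydrolysis of the ate complex; with the diol masked the substrate has no acidic hydrogen and no electrophilic group. The free boronic acid is made because it transmetalates to rhodium more readily than a pinacol ester.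

Step 12
Reactants: 19 2,4,6-trihydroxyacetophenone
Product: 20 1-[2,4-bis(benzyloxy)-6-hydroxyphenyl]ethan-1-one
Conditions: BnBr (2.1 equiv), K2CO3, DMF, rt
Reagents that add atoms: benzyl bromide, BrCc1ccccc1
Why: Williamson etherification; once the para and one ortho hydroxyl are benzylated, the last ortho hydroxyl is held in a hydrogen bond to the carbonyl oxygen and stays free.

Step 13
Reactants: 20 1-[2,4-bis(benzyloxy)-6-hydroxyphenyl]ethan-1-one
Product: 22 5,7-bis(benzyloxy)-4H-chromen-4-one, via enaminone 21 (not isolated)
Conditions: Me2NCH(OMe)2, toluene, 100 °C; then conc. HCl, CH2Cl2, 40 °C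
Reagents that add atoms: N,N-dimethylformamide dimethyl acetal, COC(OC)N(C)C
Why: Condensation of the methyl ketone with the formamide acetal gives the enaminone; acid then promotes conjugate addition of the free ortho hydroxyl and loss of dimethylamine, closing the pyranone ring, a standard chromone synthesis.

Step 14
Reactants: 18 [4-({(4R,5S)-4-[4-(benzyloxy)-3-methoxyphenyl]-2,2-dimethyl-1,3-dioxan-5-yl}oxy)-3,5-dimethoxyphenyl]boronic acid; 22 5,7-bis(benzyloxy)-4H-chromen-4-one
Product: 23 (2S)-5,7-bis(benzyloxy)-2-[4-({(4R,5S)-4-[4-(benzyloxy)-3-methoxyphenyl]-2,2-dimethyl-1,3-dioxan-5-yl}oxy)-3,5-dimethoxyphenyl]-2,3-dihydro-4H-chromen-4-one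
Conditions: 22 (2 equiv), [RhCl(C2H4)2]2 (2.5 mol%), Ph-bod* (2,5-diphenylbicyclo[2.2.2]octa-2,5-diene, antipode giving 2S, 5.5 mol%), KOH (0.3 equiv), dioxane/H2O 10:1, 40 °C
Reagents that add atoms: none
Why: Enantioselective rhodium-catalysed 1,4-addition of an arylboronic acid to a chromone: transmetalation to an aryl–rhodium species (monovalent rhodium), insertion of the C2=C3 bond and protonation of the oxa-π-allyl rhodium by water. The chiral diene shields one face of the bound enone so that the aryl group goes to the Re face of C2 (2S); the C7''/C8'' centres are too remote to interfere, so the step is catalyst-controlled. The ethylene precursor is used so that no achiral diene complex competes, and the low base loading and temperature are meant to keep ring C closed.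

Step 15
Reactants: 23 (2S)-5,7-bis(benzyloxy)-2-[4-({(4R,5S)-4-[4-(benzyloxy)-3-methoxyphenyl]-2,2-dimethyl-1,3-dioxan-5-yl}oxy)-3,5-dimethoxyphenyl]-2,3-dihydro-4H-chromen-4-one
Product: 24 (2S)-5,7-bis(benzyloxy)-2-[4-{[(1R,2S)-1-[4-(benzyloxy)-3-methoxyphenyl]-1,3-dihydroxypropan-2-yl]oxy}-3,5-dimethoxyphenyl]-2,3-dihydro-4H-chromen-4-one
Conditions: AcOH/THF/H2O 4:1:1, 40 °C
Reagents that add atoms: none
Why: Acid-catalysed hydrolysis of the isopropylidene acetal by cleavage at the acetal carbon, not at C7''. Aqueous acetic acid is too weak to ionise the benzylic C7''–O bond or to open ring C, and no alcohol solvent is present that could etherify C7''.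

Step 16
Reactants: 24 (2S)-5,7-bis(benzyloxy)-2-[4-{[(1R,2S)-1-[4-(benzyloxy)-3-methoxyphenyl]-1,3-dihydroxypropan-2-yl]oxy}-3,5-dimethoxyphenyl]-2,3-dihydro-4H-chromen-4-one
Product: 25 (2S)-5,7-dihydroxy-2-[4-{[(1R,2S)-1,3-dihydroxy-1-(4-hydroxy-3-methoxyphenyl)propan-2-yl]oxy}-3,5-dimethoxyphenyl]-2,3-dihydro-4H-chromen-4-one
Conditions: H2 (1 atm), Pd/C (10%), EtOAc/MeOH, rt
Reagents that add atoms: none
Why: Hydrogenolysis of three aryl benzyl ethers over Pd/C under neutral conditions. Aryl benzyl ethers should cleave faster than the secondary benzylic alcohol or the C2–O1 bond, so stopping after three equivalents of hydrogen should leave the ketone and all three stereocentres intact.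

## Compound list

1 | 4-bromo-2-methoxyphenol | COc1cc(Br)ccc1O | starting material
2 | 1-(benzyloxy)-4-bromo-2-methoxybenzene | COc1cc(Br)ccc1OCc1ccccc1 | intermediate
3 | diethyl bromomalonate (diethyl 2-bromopropanedioate) | CCOC(=O)C(Br)C(=O)OCC | starting material
4 | 4-bromo-2,6-dimethoxyphenol | COc1cc(Br)cc(OC)c1O | starting material
5 | diethyl 2-(4-bromo-2,6-dimethoxyphenoxy)propanedioate | CCOC(=O)C(Oc1c(OC)cc(Br)cc1OC)C(=O)OCC | intermediate
6 | 2-(4-bromo-2,6-dimethoxyphenoxy)propane-1,3-diol | OCC(CO)Oc1c(OC)cc(Br)cc1OC | intermediate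
7 | (2S)-2-(4-bromo-2,6-dimethoxyphenoxy)-3-hydroxypropyl acetate | CC(=O)OC[C@H](CO)Oc1c(OC)cc(Br)cc1OC | intermediate
8 | (2R)-2-(4-bromo-2,6-dimethoxyphenoxy)-3-[(tert-butyldimethylsilyl)oxy]propyl acetate | CC(=O)OC[C@H](CO[Si](C)(C)C(C)(C)C)Oc1c(OC)cc(Br)cc1OC | intermediate
9 | (2R)-2-(4-bromo-2,6-dimethoxyphenoxy)-3-[(tert-butyldimethylsilyl)oxy]propan-1-ol | OC[C@H](CO[Si](C)(C)C(C)(C)C)Oc1c(OC)cc(Br)cc1OC | intermediate
10 | (2S)-2-(4-bromo-2,6-dimethoxyphenoxy)-3-[(tert-butyldimethylsilyl)oxy]propanal | O=C[C@H](CO[Si](C)(C)C(C)(C)C)Oc1c(OC)cc(Br)cc1OC | intermediate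
11 | [4-(benzyloxy)-3-methoxyphenyl]lithium | [Li]c1ccc(OCc2ccccc2)c(OC)c1 | intermediate
12 | [4-(benzyloxy)-3-methoxyphenyl]titanium triisopropoxide | COc1cc([Ti](OC(C)C)(OC(C)C)OC(C)C)ccc1OCc1ccccc1 | intermediate
13 | (1R,2S)-1-[4-(benzyloxy)-3-methoxyphenyl]-2-(4-bromo-2,6-dimethoxyphenoxy)-3-[(tert-butyldimethylsilyl)oxy]propan-1-ol | COc1cc([C@@H](O)[C@H](CO[Si](C)(C)C(C)(C)C)Oc2c(OC)cc(Br)cc2OC)ccc1OCc1ccccc1 | intermediate
14 | (1R,2S)-1-[4-(benzyloxy)-3-methoxyphenyl]-2-(4-bromo-2,6-dimethoxyphenoxy)propane-1,3-diol | COc1cc([C@@H](O)[C@H](CO)Oc2c(OC)cc(Br)cc2OC)ccc1OCc1ccccc1 | intermediate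
15 | (4R,5S)-4-[4-(benzyloxy)-3-methoxyphenyl]-5-(4-bromo-2,6-dimethoxyphenoxy)-2,2-dimethyl-1,3-dioxane | COc1cc([C@@H](OC5(C)C)[C@H](CO5)Oc2c(OC)cc(Br)cc2OC)ccc1OCc1ccccc1 | intermediate
16 | [4-({(4R,5S)-4-[4-(benzyloxy)-3-methoxyphenyl]-2,2-dimethyl-1,3-dioxan-5-yl}oxy)-3,5-dimethoxyphenyl]lithium | COc1cc([C@@H](OC5(C)C)[C@H](CO5)Oc2c(OC)cc([Li])cc2OC)ccc1OCc1ccccc1 | intermediate
17 | lithium [4-({(4R,5S)-4-[4-(benzyloxy)-3-methoxyphenyl]-2,2-dimethyl-1,3-dioxan-5-yl}oxy)-3,5-dimethoxyphenyl]tri(propan-2-yloxy)borate | COc1cc([C@@H](OC5(C)C)[C@H](CO5)Oc2c(OC)cc([B-](OC(C)C)(OC(C)C)OC(C)C)cc2OC)ccc1OCc1ccccc1.[Li+] | intermediate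
18 | [4-({(4R,5S)-4-[4-(benzyloxy)-3-methoxyphenyl]-2,2-dimethyl-1,3-dioxan-5-yl}oxy)-3,5-dimethoxyphenyl]boronic acid | COc1cc([C@@H](OC5(C)C)[C@H](CO5)Oc2c(OC)cc(B(O)O)cc2OC)ccc1OCc1ccccc1 | intermediate
19 | 2,4,6-trihydroxyacetophenone | CC(=O)c1c(O)cc(O)cc1O | starting material
20 | 1-[2,4-bis(benzyloxy)-6-hydroxyphenyl]ethan-1-one | CC(=O)c1c(O)cc(OCc2ccccc2)cc1OCc1ccccc1 | intermediate
21 | (2E)-1-[2,4-bis(benzyloxy)-6-hydroxyphenyl]-3-(dimethylamino)prop-2-en-1-one | CN(C)/C=C/C(=O)c1c(O)cc(OCc2ccccc2)cc1OCc1ccccc1 | intermediate
22 | 5,7-bis(benzyloxy)-4H-chromen-4-one | O=c1ccoc2cc(OCc3ccccc3)cc(OCc3ccccc3)c12 | intermediate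
23 | (2S)-5,7-bis(benzyloxy)-2-[4-({(4R,5S)-4-[4-(benzyloxy)-3-methoxyphenyl]-2,2-dimethyl-1,3-dioxan-5-yl}oxy)-3,5-dimethoxyphenyl]-2,3-dihydro-4H-chromen-4-one | COc1cc([C@@H](OC5(C)C)[C@H](CO5)Oc2c(OC)cc([C@@H]3CC(=O)c4c(OCc6ccccc6)cc(OCc6ccccc6)cc4O3)cc2OC)ccc1OCc1ccccc1 | intermediate
24 | (2S)-5,7-bis(benzyloxy)-2-[4-{[(1R,2S)-1-[4-(benzyloxy)-3-methoxyphenyl]-1,3-dihydroxypropan-2-yl]oxy}-3,5-dimethoxyphenyl]-2,3-dihydro-4H-chromen-4-one | COc1cc([C@@H](O)[C@H](CO)Oc2c(OC)cc([C@@H]3CC(=O)c4c(OCc5ccccc5)cc(OCc5ccccc5)cc4O3)cc2OC)ccc1OCc1ccccc1 | intermediate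
25 | (2S)-5,7-dihydroxy-2-[4-{[(1R,2S)-1,3-dihydroxy-1-(4-hydroxy-3-methoxyphenyl)propan-2-yl]oxy}-3,5-dimethoxyphenyl]-2,3-dihydro-4H-chromen-4-one | COc1cc([C@@H](O)[C@H](CO)Oc2c(OC)cc([C@@H]3CC(=O)c4c(O)cc(O)cc4O3)cc2OC)ccc1O | target

## Step count and least certain steps

Total step count: 16. Longest linear sequence: 13 steps (steps 2 to 11 and 14 to 16, from 3 and 4 to 25).

**Step 8 (key step).** Two processes are most likely to go wrong. The first is loss of configuration at C8'' by enolisation of the α-aryloxy aldehyde before or during the addition. The second is incomplete facial selectivity, if a titanium chelate involving O4' and a ring B methoxy group competes with the open Felkin–Anh arrangement; hydride transfer from an isopropoxide ligand to the aldehyde is a further minor competitor. The fallback answers the facial problem; it sets out from 13, obtained as a mixture of C7'' epimers, and comes back to 13. The mixture would be oxidised with Dess–Martin periodinane to the ketone (2S)-1-[4-(benzyloxy)-3-methoxyphenyl]-2-(4-bromo-2,6-dimethoxyphenoxy)-3-[(tert-butyldimethylsilyl)oxy]propan-1-one F1. F1 would then be reduced with Zn(BH4)2 in Et2O at −30 °C. Zinc bridging the carbonyl oxygen and O4' (Cram chelate) exposes the face beside the C8'' hydrogen, and hydride delivery from that side gives the same anti alcohol, so the C7'' centre is set by chelation-controlled reduction instead of by aryl addition.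

**Step 4.** The risk is insufficient discrimination between the two enantiotopic arms, because the bulky 2,6-dimethoxyaryloxy group differs from the substituents for which the lipase preference is established; acetylation of the opposite arm or racemisation of 7 by acyl migration are the related failures. The fallback takes C8'' from the chiral pool; it sets out from phenol 4 and comes back at alcohol 9. Purchased methyl (2R)-2,3-dihydroxypropanoate F2 would be silylated at the primary hydroxyl (TBSCl, imidazole) to methyl (2R)-3-[(tert-butyldimethylsilyl)oxy]-2-hydroxypropanoate F3. Mitsunobu reaction of F3 with 4 (PPh3, diisopropyl azodicarboxylate, toluene) would give, with inversion, methyl (2S)-2-(4-bromo-2,6-dimethoxyphenoxy)-3-[(tert-butyldimethylsilyl)oxy]propanoate F4. LiBH4 reduction of F4 would give 9.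

**Step 14.** The risk is slow conjugate addition, because the 5-benzyloxy group makes the chromone electron-rich and crowds the carbonyl that must bind rhodium. Protodeboronation of 18 would then consume the advanced fragment, and base-induced opening of ring C would erode C2. The fallback builds ring C from a chalcone; it sets out from 15 and 20 and comes back at 23. Bromine–lithium exchange of 15 and quenching with DMF would give 4-({(4R,5S)-4-[4-(benzyloxy)-3-methoxyphenyl]-2,2-dimethyl-1,3-dioxan-5-yl}oxy)-3,5-dimethoxybenzaldehyde F5. Claisen–Schmidt condensation of F5 with 20 (KOH, EtOH) would give (2E)-1-[2,4-bis(benzyloxy)-6-hydroxyphenyl]-3-[4-({(4R,5S)-4-[4-(benzyloxy)-3-methoxyphenyl]-2,2-dimethyl-1,3-dioxan-5-yl}oxy)-3,5-dimethoxyphenyl]prop-2-en-1-one F6. NaOAc in refluxing EtOH would close ring C by oxa-Michael addition without control at C2, giving 23 together with (2R)-5,7-bis(benzyloxy)-2-[4-({(4R,5S)-4-[4-(benzyloxy)-3-methoxyphenyl]-2,2-dimethyl-1,3-dioxan-5-yl}oxy)-3,5-dimethoxyphenyl]-2,3-dihydro-4H-chromen-4-one F7. The two are diastereomers and would be separated by chromatography or crystallisation.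

**Step 16.** The risk is over-reduction: hydrogenolysis of the C7''–O bond, which is benzylic and activated by the para oxygen, or of the benzylic C2–O1 bond of ring C. The fallback reverses the order of the last two operations; it sets out from 23 and comes back at 25. Hydrogenolysis of 23 (H2, Pd/C) with the acetal in place, where the C7'' oxygen is held in a ring between the gem-dimethyl carbon and the aryloxy substituent and is less accessible to the metal surface, would give (2S)-5,7-dihydroxy-2-[4-({(4R,5S)-4-(4-hydroxy-3-methoxyphenyl)-2,2-dimethyl-1,3-dioxan-5-yl}oxy)-3,5-dimethoxyphenyl]-2,3-dihydro-4H-chromen-4-one F8. Aqueous acetic acid at 40 °C would then release 25.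

## Further compounds

F1 | step 8 | (2S)-1-[4-(benzyloxy)-3-methoxyphenyl]-2-(4-bromo-2,6-dimethoxyphenoxy)-3-[(tert-butyldimethylsilyl)oxy]propan-1-one | COc1cc(C(=O)[C@H](CO[Si](C)(C)C(C)(C)C)Oc2c(OC)cc(Br)cc2OC)ccc1OCc1ccccc1
F2 | step 4 | methyl (2R)-2,3-dihydroxypropanoate | COC(=O)[C@H](O)CO
F3 | step 4 | methyl (2R)-3-[(tert-butyldimethylsilyl)oxy]-2-hydroxypropanoate | COC(=O)[C@H](O)CO[Si](C)(C)C(C)(C)C
F4 | step 4 | methyl (2S)-2-(4-bromo-2,6-dimethoxyphenoxy)-3-[(tert-butyldimethylsilyl)oxy]propanoate | COC(=O)[C@@H](Oc1c(OC)cc(Br)cc1OC)CO[Si](C)(C)C(C)(C)C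
F5 | step 14 | 4-({(4R,5S)-4-[4-(benzyloxy)-3-methoxyphenyl]-2,2-dimethyl-1,3-dioxan-5-yl}oxy)-3,5-dimethoxybenzaldehyde | COc1cc([C@@H](OC5(C)C)[C@H](CO5)Oc2c(OC)cc(C=O)cc2OC)ccc1OCc1ccccc1
F6 | step 14 | (2E)-1-[2,4-bis(benzyloxy)-6-hydroxyphenyl]-3-[4-({(4R,5S)-4-[4-(benzyloxy)-3-methoxyphenyl]-2,2-dimethyl-1,3-dioxan-5-yl}oxy)-3,5-dimethoxyphenyl]prop-2-en-1-one | COc1cc([C@@H](OC5(C)C)[C@H](CO5)Oc2c(OC)cc(/C=C/C(=O)c3c(O)cc(OCc4ccccc4)cc3OCc3ccccc3)cc2OC)ccc1OCc1ccccc1
F7 | step 14 | (2R)-5,7-bis(benzyloxy)-2-[4-({(4R,5S)-4-[4-(benzyloxy)-3-methoxyphenyl]-2,2-dimethyl-1,3-dioxan-5-yl}oxy)-3,5-dimethoxyphenyl]-2,3-dihydro-4H-chromen-4-one | COc1cc([C@@H](OC5(C)C)[C@H](CO5)Oc2c(OC)cc([C@H]3CC(=O)c4c(OCc6ccccc6)cc(OCc6ccccc6)cc4O3)cc2OC)ccc1OCc1ccccc1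
F8 | step 16 | (2S)-5,7-dihydroxy-2-[4-({(4R,5S)-4-(4-hydroxy-3-methoxyphenyl)-2,2-dimethyl-1,3-dioxan-5-yl}oxy)-3,5-dimethoxyphenyl]-2,3-dihydro-4H-chromen-4-one | COc1cc([C@@H](OC5(C)C)[C@H](CO5)Oc2c(OC)cc([C@@H]3CC(=O)c4c(O)cc(O)cc4O3)cc2OC)ccc1O
A1 | alternative 1 | (2S)-5,7-bis(benzyloxy)-2-[4-({(4R,5S)-4-[4-(benzyloxy)-3-methoxyphenyl]-2,2-dimethyl-1,3-dioxan-5-yl}oxy)-3,5-dimethoxyphenyl]-2,3-dihydro-4H-chromen-4-one | COc1cc([C@@H](OC5(C)C)[C@H](CO5)Oc2c(OC)cc([C@@H]3CC(=O)c4c(OCc6ccccc6)cc(OCc6ccccc6)cc4O3)cc2OC)ccc1OCc1ccccc1
A2 | alternative 2 | ethyl (4S,5R)-5-[3-methoxy-4-(pivaloyloxy)phenyl]-1,3,2-dioxathiolane-4-carboxylate 2,2-dioxide | COc1cc([C@H]2OS(=O)(=O)O[C@@H]2C(=O)OCC)ccc1OC(=O)C(C)(C)C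
A3 | alternative 2 | ethyl (2R,3R)-2-(4-bromo-2,6-dimethoxyphenoxy)-3-hydroxy-3-[3-methoxy-4-(pivaloyloxy)phenyl]propanoate | COc1cc([C@@H](O)[C@H](C(=O)OCC)Oc2c(OC)cc(Br)cc2OC)ccc1OC(=O)C(C)(C)C
A4 | alternative 3 | 4-(benzyloxy)-3-methoxybenzaldehyde | COc1cc(C=O)ccc1OCc1ccccc1
A5 | alternative 3 | 2-[(2E)-3-(4-bromo-2,6-dimethoxyphenoxy)prop-2-en-1-yl]-4,4,5,5-tetramethyl-1,3,2-dioxaborolane | COc1cc(Br)cc(OC)c1O/C=C/CB1OC(C)(C)C(C)(C)O1
A6 | alternative 3 | (1R,2S)-1-[4-(benzyloxy)-3-methoxyphenyl]-2-(4-bromo-2,6-dimethoxyphenoxy)but-3-en-1-ol | COc1cc([C@@H](O)[C@H](C=C)Oc2c(OC)cc(Br)cc2OC)ccc1OCc1ccccc1
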